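## Analysis of the target

Compound 19 is a 3,3''-linked biflavanone. A liquiritigenin unit (rings A, C and B; 7-OH and 4'-OH) is bonded through C3 to C3'' of a naringenin unit (rings A'', C'' and B''; 5''-OH, 7''-OH and a 4-hydroxyphenyl group on C2''). The two halves differ only in the 5''-hydroxyl, so no dimerisation of a single monomer can deliver the compound.

The four contiguous stereocentres C2, C3, C3'' and C2'' are 2S, 3R, 3''R and 2''S. In each pyranone ring the aryl group and the other half are trans, and both halves have the same sense, so the molecule is the pseudo-C2 diastereomer and not the meso-like one.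

C3 and C3'' each lie α to a ketone and can be equilibrated to the trans arrangement. C2 and C2'' are benzylic aryl-ether carbons that cannot be repaired: base opens a pyranone ring by E1cB to a chalcone, and acid ionises the 4-oxybenzylic C–O bond. The five phenols call for one protecting group that leaves under neutral conditions.

The difficulty is twofold. The central C3–C3'' bond joins two tertiary carbons, each flanked by a carbonyl group. C2 and C2'', four bonds apart, must each be set absolutely, because only that fixes their relation to one another.

The plan rests on one feature. C4 is an aryl ketone carbon bonded to C3, and C3 stands β to the second carbonyl C4'' through C3''. The unit O=C4–C3–C3''–C4''=O is therefore a 1,4-diketone, and the C3–C4 bond can be made by adding the acyl-anion equivalent of a ring A salicylaldehyde to an enone C3=C3''–C4''=O that is tethered through O1 and C2.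

## Retrosynthetic reasoning

**19 to 18.** The five O–benzyl bonds are cut last. Benzyl ethers survive every earlier step (organomagnesium addition, hydride base, metathesis, carbene catalysis, boron aldol, carbonate) and leave by hydrogenolysis, which touches none of the four stereocentres. The forward step only has to stop before the benzylic C2–O1 and C2''–O1'' bonds are attacked.

**18 to 16 by way of 17.** In 18 the aryl ether bond O1''–C8a'' is cut. The oxygen goes back to C2'' as a free carbinol and C8a'' takes a fluorine, which gives 16. This bond is chosen over C2''–O1'' because its formation leaves all four bonds at C2'' untouched, so the configuration set in 16 passes into the ring with retention. A closure at the benzylic carbon would instead need a substitution at a 4-oxybenzylic centre. The forward reaction is an addition–elimination on the fluoroarene, activated by the ortho ketone C4''. It first gives the 2'',3''-cis isomer 17, whose C3'' is α to the new ring ketone and moves to the trans isomer 18 under the same base.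

**16 to 14 and 1 by way of 15.** The C3''–C2'' bond is cut in the aldol sense, which leaves the methylene ketone 14 and aldehyde 1. This is the natural place because C3'' is the only methylene α to a carbonyl in 14, and the aldol brings in ring B'' and the oxygen that becomes O1''. The forward reaction must enolise C3'' rather than the methine C3, and must deliver the S configuration at C2''. The Z boron enolate 15 and a closed transition state are expected to do both. The second new centre, C3'', need not be right at this stage.

**14 to 13.** The C3–C4 bond is cut, which is the key disconnection. It turns ketone C4 back into the aldehyde of a salicylaldehyde ether and C3–C3'' back into the double bond of an E-enone, giving 13. Nothing else in the molecule offers a 1,4-dicarbonyl relationship across a ring-forming bond. The gain is that one step closes ring C, completes a protected liquiritigenin unit at the right oxidation level, and leaves the second carbonyl C4'' with its fluorinated ring A'' ready for the aldol and ring closure. The forward reaction needs the acyl-anion equivalent of the aldehyde to add in the conjugate sense, and C3 to end trans to the C2 aryl group.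

**13 to 6 and 12.** The C3=C3'' double bond is cut by cross-metathesis into the terminal alkenes 6 and 12. This places the only stereocentre of 13 in the simpler fragment 6 and keeps the base-sensitive γ-aryloxy enone out of all earlier steps. The forward reaction must give the E alkene and leave the allylic stereocentre alone.

**6 to 4 and 5, and 4 to 1 and 2 by way of 3.** In 6 the aryl–oxygen bond O1–C8a is cut, which gives the allylic alcohol 4 and the fluoroarene 5. As in the later ring closure, forming the aryl C–O bond cannot disturb the carbinol carbon, so the S configuration of 4 becomes C2 of the target unchanged. Alcohol 4 comes from racemic 3 by enzymatic resolution, and 3 from 1 and 2. Resolution is preferred to a direct asymmetric transfer of an unsubstituted vinyl group because it is dependable, and the loss of half the material falls on the cheapest stage.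

**12 to 7 by way of 11, 10, 9 and 8.** The vinyl ketone 12 is traced through the allylic alcohol 11 to aldehyde 10 and reagent 2. Aldehyde 10 comes by formylation (through iminium salt 9) of the bis-benzyl ether 8 of 7. The formyl group enters between a benzyloxy group and the fluorine, which is exactly the pattern that later puts the fluorine on C8a'' and the oxygens on C5'' and C7''.

## Alternatives that were turned down

**Alternative 1:** The disconnection cuts C2–C3 and C2''–C3'' together as two aldol bonds and leads back to the open-chain 1,4-diketone A1 and two molecules of aldehyde 1. In the forward step A1 would be enolised twice with a chiral dialkylboron triflate and an amine, and the bis(Z-enolate) would add to 1 to give the bis-aldol A2. After removal of the silyl groups both pyranone rings would be closed by the phenols displacing the activated carbinols with inversion.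

- In its favour: it is the most convergent plan, it uses the near-symmetry of the target, and it makes two C–C bonds and all four stereocentres in one operation from a simple precursor. On step count it is clearly stronger than the chosen route.
- Against it: the second enolisation has to occur next to an enolate or aldolate already in place. A 1,4-diketone under a Lewis acid tends to cyclodehydrate to a furan. Reagent control alone has to fix four centres, including the C3/C3'' relationship, so errors multiply. Both ring closures are substitutions at 4-alkoxybenzylic carbinols, where ionisation and elimination to a chalcone compete with clean inversion.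
- Comparison: the chosen route needs one aldol only, on a substrate whose own bias is expected to agree with the reagent. It closes both rings at aryl carbons or by C–C bond formation, so no substitution takes place at C2 or C2''.

**Alternative 2:** The disconnection cuts the four bonds around the two carbonyl carbons (C4a–C4, C4–C3, C3''–C4'', C4''–C4a''). Both carbonyl groups would come from a double carbonylation, and C3 and C3'' would be the carbons of an alkyne. In the forward step a zerovalent palladium–bisphosphine catalyst would insert into an aryl iodide and take up the first carbonyl. Syn-acylpalladation of the tethered alkyne would close the first pyranone, a second carbonylation would follow at the vinylpalladium, and coupling with a tethered arylboronate would close the second ring to give the ene-dione A3. Reduction of C3=C3'' and equilibration would finish the skeleton.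

- In its favour: C2 and C2'' are set on a simple alkyne-diol precursor before the cascade, both ketones appear at the right oxidation level, and two rings and four C–C bonds form at once. On paper it is the shortest route.
- Against it: nothing enforces the order of events. Direct carbonylative or plain coupling of the arylpalladium with the boronate can precede alkyne insertion. More seriously, A3 is a tautomer of a chromone: C2–H and C2''–H are benzylic, α to oxygen and γ to a carbonyl, so a proton shift into the aromatic pyranone would erase one of the two centres that cannot be repaired. The tetrasubstituted double bond must then be reduced in a crowded environment.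
- Comparison: the chosen route is longer, but its ring-forming step is a well-established reaction on exactly this substrate class, and it never passes through an intermediate in which C2 is vinylogously acidic after the skeleton is built.

**Alternative 3:** The disconnection cuts C3''–C4'' and O1''–C2'' in a [4+2] sense and leads to the 3-styrylflavan A4 and the salicylaldehyde A5, with C4 and C4'' at the ether oxidation level. In the forward step A5 and an orthoformate would give an O-methyl oxocarbenium ion (a protonated ortho-quinone methide) under a chiral phosphoric acid, which would add across the electron-rich styryl double bond of A4 to give the bis(4-methoxyflavan) A6.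

- In its favour: the trans relationship of C2'' and C3'' follows stereospecifically from the E alkene, the polarity of the two partners secures the regiochemistry, and no epimerisable centre exists while the skeleton is assembled. In this respect it is stronger than the chosen route, which has to manage two enolisable centres.
- Against it: the face of the styrene has to be chosen by the catalyst next to the C3 centre without any binding site. A4 costs about as many steps as the whole first half of the chosen route and carries acid-labile 4-oxybenzylic ethers at C2 and C4 under the very acid that the step needs. Two benzylic methyl ethers must later be oxidised to ketones in the presence of five benzyl ethers and of C2–H and C2''–H.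
- Comparison: the chosen route has the right oxidation level from the start. C4 is formed as a ketone in the key step, and C4'' is the acceptor carbonyl.

Key step: step 9

## Assumptions

- Compounds 1, 2, 5 and 7 are taken as purchased.
- Step 9: the (5aS,10bR) antipode of the triazolium salt is written as the one matched with the S centre at C2. A trial with both antipodes settles this, and because C3 is epimerisable the trans product results in either case.
- Step 10: (−)-(Ipc)2BOTf, made from (+)-α-pinene, is written as the antipode whose Z-enolates add to the Si face of aldehyde 1. If a trial shows the opposite, the mirror-image reagent from (−)-α-pinene is used and nothing else changes.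

## Route

Step 1
Reactants: 1 4-(benzyloxy)benzaldehyde; 2 vinylmagnesium bromide
Product: 3 rac-1-[4-(benzyloxy)phenyl]prop-2-en-1-ol
Conditions: CH2=CHMgBr, THF, −20 → 0 °C; then H2O
Reagents that add atoms: none
Why: Grignard 1,2-addition to a non-enolisable aryl aldehyde should give the racemic secondary allylic alcohol; the benzyl ether is inert.

Step 2
Reactants: 3 rac-1-[4-(benzyloxy)phenyl]prop-2-en-1-ol
Product: 4 (S)-1-[4-(benzyloxy)phenyl]prop-2-en-1-ol
Conditions: Novozym 435 (immobilised Candida antarctica lipase B), vinyl acetate, t-BuOMe, 30 °C, to just past half conversion; chromatography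
Reagents that add atoms: none
Why: Lipase-catalysed kinetic resolution by transesterification; with aryl as the large and vinyl as the medium group the enzyme is expected to acylate the R enantiomer much faster, so the S alcohol (the future C2) remains and is separated from the R acetate. Running slightly past half conversion protects the enantiomeric purity of the recovered alcohol.

Step 3
Reactants: 4 (S)-1-[4-(benzyloxy)phenyl]prop-2-en-1-ol; 5 4-(benzyloxy)-2-fluorobenzaldehyde
Product: 6 4-(benzyloxy)-2-{[(1S)-1-[4-(benzyloxy)phenyl]prop-2-en-1-yl]oxy}benzaldehyde
Conditions: NaH (1.05 equiv), DMF, 0 °C; then 5, 0 → 25 °C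
Reagents that add atoms: none
Why: Nucleophilic aromatic substitution: the sodium alkoxide of 4 displaces fluoride ortho to the formyl group through a formyl-stabilised anionic σ-complex. The carbinol C–O bond is not involved, so the S centre is carried over with retention. Exact stoichiometry of base and low temperature are meant to hold back hydride transfer to the aldehyde and prototropic isomerisation of the allylic alkoxide.

Step 4
Reactants: 7 5-fluororesorcinol
Product: 8 1,3-bis(benzyloxy)-5-fluorobenzene
Conditions: BnBr, K2CO3, DMF, 60 °C
Reagents that add atoms: benzyl bromide, BrCc1ccccc1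
Why: Williamson ether synthesis on both phenols; the unactivated aryl fluoride is not displaced.

Step 5
Reactants: 8 1,3-bis(benzyloxy)-5-fluorobenzene
Product: 10 2,4-bis(benzyloxy)-6-fluorobenzaldehyde, via aryl iminium chloride 9 (not isolated)
Conditions: POCl3, DMF, 0 → 60 °C; then H2O, 0 → 25 °C
Reagents that add atoms: N,N-dimethylformamide, CN(C)C=O; water, O
Why: Vilsmeier–Haack formylation of an electron-rich arene, with hydrolysis of the iminium salt on work-up. Attack is expected para to one benzyloxy group and ortho to the other at the site flanked by the small fluorine rather than by two benzyloxy groups; any 2,6-bis(benzyloxy) isomer would be removed by crystallisation or chromatography.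

Step 6
Reactants: 10 2,4-bis(benzyloxy)-6-fluorobenzaldehyde; 2 vinylmagnesium bromide
Product: 11 rac-1-[2,4-bis(benzyloxy)-6-fluorophenyl]prop-2-en-1-ol
Conditions: CH2=CHMgBr, THF, −78 → 0 °C; then H2O
Reagents that add atoms: none
Why: Grignard 1,2-addition; at low temperature carbonyl addition is far faster than displacement of the ortho fluoride. The new carbinol centre is destroyed in the next step, so the racemate is used.

Step 7
Reactants: 11 rac-1-[2,4-bis(benzyloxy)-6-fluorophenyl]prop-2-en-1-ol
Product: 12 1-[2,4-bis(benzyloxy)-6-fluorophenyl]prop-2-en-1-one
Conditions: MnO2 (excess), CH2Cl2, 23 °C; filtered and used at once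
Reagents that add atoms: none
Why: MnO2 oxidation of an alcohol that is both benzylic and allylic; the neutral heterogeneous conditions spare the polymerisation-prone aryl vinyl ketone, which is not stored.

Step 8
Reactants: 6 4-(benzyloxy)-2-{[(1S)-1-[4-(benzyloxy)phenyl]prop-2-en-1-yl]oxy}benzaldehyde; 12 1-[2,4-bis(benzyloxy)-6-fluorophenyl]prop-2-en-1-one
Product: 13 4-(benzyloxy)-2-{[(1S,2E)-1-[4-(benzyloxy)phenyl]-4-[2,4-bis(benzyloxy)-6-fluorophenyl]-4-oxobut-2-en-1-yl]oxy}benzaldehyde
Conditions: second-generation Hoveyda–Grubbs catalyst, (H2IMes)Cl2Ru=CH(C6H4-2-O-i-Pr) (5 mol%), 12 (3 equiv), CH2Cl2, 40 °C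
Reagents that add atoms: none
Why: Olefin cross-metathesis between a hindered allylic ether that homodimerises slowly and an electron-poor vinyl ketone used in excess. The conjugated enone should form as the E isomer, and the allylic stereocentre takes no part. The aldehyde, the aryl fluoride and the benzyl ethers are tolerated by the ruthenium alkylidene.

Step 9
Reactants: 13 4-(benzyloxy)-2-{[(1S,2E)-1-[4-(benzyloxy)phenyl]-4-[2,4-bis(benzyloxy)-6-fluorophenyl]-4-oxobut-2-en-1-yl]oxy}benzaldehyde
Product: 14 (2S,3R)-7-(benzyloxy)-2-[4-(benzyloxy)phenyl]-3-{2-[2,4-bis(benzyloxy)-6-fluorophenyl]-2-oxoethyl}chroman-4-one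
Conditions: (5aS,10bR)-2-(pentafluorophenyl)-5a,10b-dihydro-4H,6H-indeno[2,1-b][1,2,4]triazolo[4,3-d][1,4]oxazin-2-ium tetrafluoroborate (12 mol%), KN(SiMe3)2 (10 mol%), toluene, 23 °C
Reagents that add atoms: none
Why: The carbene released from the triazolium salt adds to the aldehyde, and proton transfer gives the nucleophilic enaminol, an acyl-anion equivalent. Its carbon adds to C3, the β-carbon of the E-enone; protonation at C3'' and loss of the carbene then give the ketone C4=O and the 1,4-diketone. This is the intramolecular Stetter reaction, which is established for salicylaldehyde ethers of γ-hydroxy enones and enoates and gives 3-substituted chroman-4-ones. Ring C closes in the 6-exo-trig mode, with C4 attacking C3 while the C3=C3'' bond lies outside the forming ring. The new centre C3 is controlled by the S centre at C2: in the chair-like addition transition state the C2 aryl group sits pseudo-equatorial and the enone arm takes the trans position, and the matched antipode of the catalyst reinforces this. Because C3 is α to C4=O, any cis isomer should go over to the trans isomer in the medium or on brief contact with DBU. The step needs conjugate acylation to win over benzoin-type addition and over removal of C2–H, which is γ to the ketone; the ortho tether and the E geometry make the six-membered addition fast, and the base is kept below the amount of azolium so that no amide base is free. No bond to C2 is made or broken.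

Step 10
Reactants: 14 (2S,3R)-7-(benzyloxy)-2-[4-(benzyloxy)phenyl]-3-{2-[2,4-bis(benzyloxy)-6-fluorophenyl]-2-oxoethyl}chroman-4-one; 1 4-(benzyloxy)benzaldehyde
Product: 16 (2S,3R)-7-(benzyloxy)-2-[4-(benzyloxy)phenyl]-3-{(2S,3S)-1-[2,4-bis(benzyloxy)-6-fluorophenyl]-3-[4-(benzyloxy)phenyl]-3-hydroxy-1-oxopropan-2-yl}chroman-4-one, via diisopinocampheylboron Z-enolate 15 (not isolated)
Conditions: (−)-(Ipc)2BOTf, i-Pr2NEt, CH2Cl2, −78 → 0 °C; 1, −78 → −20 °C; H2O2, pH 7 buffer, MeOH, 0 °C
Reagents that add atoms: none
Why: Boron-mediated aldol reaction: soft enolisation is expected at the methylene C3'' rather than at the hindered methine C3 and to give the Z-enolate, which reacts through a closed chair transition state to the 2'',3''-syn adduct. With C3–H eclipsing the enolate to avoid allylic strain, the aldehyde approaches the face away from the C2 aryl group, which leads to S at C3'' and S at C2''; the chosen ligand antipode favours the same aldehyde face, so substrate and reagent reinforce. Only C2'' has to be right here, since C3'' is corrected in step 11.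

Step 11
Reactants: 16 (2S,3R)-7-(benzyloxy)-2-[4-(benzyloxy)phenyl]-3-{(2S,3S)-1-[2,4-bis(benzyloxy)-6-fluorophenyl]-3-[4-(benzyloxy)phenyl]-3-hydroxy-1-oxopropan-2-yl}chroman-4-one
Product: 18 (2S,3R)-7-(benzyloxy)-2-[4-(benzyloxy)phenyl]-3-{(2S,3R)-5,7-bis(benzyloxy)-2-[4-(benzyloxy)phenyl]-4-oxochroman-3-yl}chroman-4-one, via 2'',3''-cis pentabenzyl biflavanone 17 (not isolated)
Conditions: K2CO3 (3 equiv), DMF, 25 → 50 °C
Reagents that add atoms: none
Why: Intramolecular nucleophilic aromatic substitution: the C2'' alkoxide displaces the fluoride ortho to the C4'' ketone and closes ring C'' as a six-membered ring, with retention at C2'' because its C–O bond persists. The first-formed cis isomer 17 has C3'' α to the ring ketone and should epimerise through the enolate to the trans isomer 18 under the same base. Carbonate and moderate temperature are chosen to hold back retro-aldol cleavage and E1cB opening of either pyranone.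

Step 12
Reactants: 18 (2S,3R)-7-(benzyloxy)-2-[4-(benzyloxy)phenyl]-3-{(2S,3R)-5,7-bis(benzyloxy)-2-[4-(benzyloxy)phenyl]-4-oxochroman-3-yl}chroman-4-one
Product: 19 (2S,3R)-7-hydroxy-2-(4-hydroxyphenyl)-3-[(2S,3R)-5,7-dihydroxy-2-(4-hydroxyphenyl)-4-oxochroman-3-yl]chroman-4-one
Conditions: H2 (1 atm), 10% Pd/C, EtOAc–MeOH, 23 °C; stopped when uptake ceases
Reagents that add atoms: none
Why: Hydrogenolysis of the five aryl benzyl ethers under neutral conditions. The electron-rich aryl ketones reduce slowly, and stopping at the end of uptake should avoid cleavage of the benzylic C2–O1 and C2''–O1'' bonds. No stereocentre is touched.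

## Compound list

1 | 4-(benzyloxy)benzaldehyde | O=Cc1ccc(OCc2ccccc2)cc1 | starting material
2 | vinylmagnesium bromide | C=C[Mg]Br | starting material
3 | rac-1-[4-(benzyloxy)phenyl]prop-2-en-1-ol | C=CC(O)c1ccc(OCc2ccccc2)cc1 | intermediate
4 | (S)-1-[4-(benzyloxy)phenyl]prop-2-en-1-ol | O[C@H](c1ccc(OCc2ccccc2)cc1)C=C | intermediate
5 | 4-(benzyloxy)-2-fluorobenzaldehyde | O=Cc1ccc(OCc2ccccc2)cc1F | starting material
6 | 4-(benzyloxy)-2-{[(1S)-1-[4-(benzyloxy)phenyl]prop-2-en-1-yl]oxy}benzaldehyde | O=Cc1ccc(OCc2ccccc2)cc1O[C@H](c1ccc(OCc2ccccc2)cc1)C=C | intermediate
7 | 5-fluororesorcinol (5-fluorobenzene-1,3-diol) | Oc1cc(O)cc(F)c1 | starting material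
8 | 1,3-bis(benzyloxy)-5-fluorobenzene | Fc1cc(OCc2ccccc2)cc(OCc2ccccc2)c1 | intermediate
9 | N-{[2,4-bis(benzyloxy)-6-fluorophenyl]methylidene}-N-methylmethanaminium chloride | C[N+](C)=Cc1c(F)cc(OCc2ccccc2)cc1OCc1ccccc1.[Cl-] | intermediate (not isolated)
10 | 2,4-bis(benzyloxy)-6-fluorobenzaldehyde | O=Cc1c(F)cc(OCc2ccccc2)cc1OCc1ccccc1 | intermediate
11 | rac-1-[2,4-bis(benzyloxy)-6-fluorophenyl]prop-2-en-1-ol | C=CC(O)c1c(F)cc(OCc2ccccc2)cc1OCc1ccccc1 | intermediate
12 | 1-[2,4-bis(benzyloxy)-6-fluorophenyl]prop-2-en-1-one | C=CC(=O)c1c(F)cc(OCc2ccccc2)cc1OCc1ccccc1 | intermediate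
13 | 4-(benzyloxy)-2-{[(1S,2E)-1-[4-(benzyloxy)phenyl]-4-[2,4-bis(benzyloxy)-6-fluorophenyl]-4-oxobut-2-en-1-yl]oxy}benzaldehyde | O=Cc1ccc(OCc2ccccc2)cc1O[C@H](c1ccc(OCc2ccccc2)cc1)/C=C/C(=O)c1c(F)cc(OCc2ccccc2)cc1OCc1ccccc1 | intermediate
14 | (2S,3R)-7-(benzyloxy)-2-[4-(benzyloxy)phenyl]-3-{2-[2,4-bis(benzyloxy)-6-fluorophenyl]-2-oxoethyl}chroman-4-one | O=C1c2ccc(OCc3ccccc3)cc2O[C@H](c2ccc(OCc3ccccc3)cc2)[C@H]1CC(=O)c1c(F)cc(OCc2ccccc2)cc1OCc1ccccc1 | intermediate
15 | diisopinocampheylboron (Z)-enolate of 14 across C3''=C4'' (isopinocampheyl groups from (+)-α-pinene) | O=C1c2ccc(OCc3ccccc3)cc2O[C@H](c2ccc(OCc3ccccc3)cc2)[C@H]1/C=C(\OB([C@@H]1C[C@@H]2C[C@@H](C2(C)C)[C@H]1C)[C@@H]1C[C@@H]2C[C@@H](C2(C)C)[C@H]1C)c1c(F)cc(OCc2ccccc2)cc1OCc1ccccc1 | intermediate (not isolated)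
16 | (2S,3R)-7-(benzyloxy)-2-[4-(benzyloxy)phenyl]-3-{(2S,3S)-1-[2,4-bis(benzyloxy)-6-fluorophenyl]-3-[4-(benzyloxy)phenyl]-3-hydroxy-1-oxopropan-2-yl}chroman-4-one | O=C1c2ccc(OCc3ccccc3)cc2O[C@H](c2ccc(OCc3ccccc3)cc2)[C@H]1[C@H](C(=O)c1c(F)cc(OCc2ccccc2)cc1OCc1ccccc1)[C@H](O)c1ccc(OCc2ccccc2)cc1 | intermediate
17 | (2S,3R)-7-(benzyloxy)-2-[4-(benzyloxy)phenyl]-3-{(2S,3S)-5,7-bis(benzyloxy)-2-[4-(benzyloxy)phenyl]-4-oxochroman-3-yl}chroman-4-one (2'',3''-cis) | O=C1c2ccc(OCc3ccccc3)cc2O[C@H](c2ccc(OCc3ccccc3)cc2)[C@H]1[C@@H]1C(=O)c2c(OCc3ccccc3)cc(OCc3ccccc3)cc2O[C@@H]1c1ccc(OCc2ccccc2)cc1 | intermediate (not isolated)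
18 | (2S,3R)-7-(benzyloxy)-2-[4-(benzyloxy)phenyl]-3-{(2S,3R)-5,7-bis(benzyloxy)-2-[4-(benzyloxy)phenyl]-4-oxochroman-3-yl}chroman-4-one (pentabenzyl ether of the target) | O=C1c2ccc(OCc3ccccc3)cc2O[C@H](c2ccc(OCc3ccccc3)cc2)[C@H]1[C@H]1C(=O)c2c(OCc3ccccc3)cc(OCc3ccccc3)cc2O[C@@H]1c1ccc(OCc2ccccc2)cc1 | intermediate
19 | (2S,3R)-7-hydroxy-2-(4-hydroxyphenyl)-3-[(2S,3R)-5,7-dihydroxy-2-(4-hydroxyphenyl)-4-oxochroman-3-yl]chroman-4-one (CNP0138443.1) | O=C1c2ccc(O)cc2O[C@H](c2ccc(O)cc2)[C@H]1[C@H]1C(=O)c2c(O)cc(O)cc2O[C@@H]1c1ccc(O)cc1 | target

## Step count and least certain steps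

Total: 12 steps. Longest linear sequence: 9 steps (steps 4 to 12, from 7 to 19).

**Step 9 (key step).**
- What may go wrong: C2–H in 13 is benzylic, α to oxygen and γ to the enone carbonyl. Deprotonation there by the carbene or by stray base would erode the configuration at C2 or move the double bond into an enol ether. The bulky C2 aryl group and the electron-rich aldehyde may slow the conjugate addition enough for benzoin-type dimerisation to compete. Incomplete trans selectivity is the least serious problem, since DBU corrects it.
- Fallback, from 13, returning at 14: Pinnick oxidation of 13 (NaClO2, NaH2PO4, 2-methylbut-2-ene, t-BuOH–H2O) gives the benzoic acid F1. Under visible-light photoredox catalysis with PPh3 ([Ir(dF(CF3)ppy)2(dtbbpy)]PF6, K2HPO4, CH2Cl2–H2O, blue light) the carboxylate is deoxygenated to the aroyl radical, which closes 6-exo-trig onto C3 of the enone. Reduction of the resulting α-keto radical and protonation give 14 together with the 2,3-cis epimer F2, which DBU converts into 14. The nucleophilic acyl radical is polarity-matched with the enone, and no base able to remove C2–H is present.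

**Step 10.**
- What may go wrong: the boron triflate may bind the more Lewis-basic chromanone carbonyl and enolise C3, or the bulky reagent may enolise the hindered ketone incompletely. Facial selectivity at C2'' may be poor if the substrate bias is weaker than, or opposed to, the model used here. The adduct may revert by retro-aldol on work-up.
- Fallback, from 14, returning at 16: the control is changed from soft enolisation with a chiral boron reagent to kinetic deprotonation under substrate control. LiN(SiMe3)2 in THF at −78 °C removes a proton from the methylene C3'' and gives the lithium (Z)-enolate F3. Addition of 1 at −78 °C through a closed transition state and a cold quench with acetic acid give 16. Any C2'' epimer is carried on and removed after step 11, where the two all-trans pentabenzyl ethers are diastereomers.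

**Step 11.**
- What may go wrong: the alkoxide of 16 may fragment by retro-aldol to 14 and 1 (both recoverable) or eliminate water before it attacks the fluoroarene. Prolonged contact with carbonate may open either pyranone by E1cB and so erode C2 or C2''.
- Fallback, from 16, returning at 18: ring closure and equilibration are separated and the carbinol is masked. Et3SiOTf and 2,6-lutidine give the triethylsilyl ether F4, which cannot fragment during handling. Anhydrous CsF in DMF at 0 °C releases the alkoxide without a Brønsted base, so it cyclises to 17, and catalytic DBU in toluene then converts 17 into 18.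

**Step 8.**
- What may go wrong: the hindered allylic ether may react slowly while the vinyl ketone polymerises, and ruthenium hydride species may move the double bond of 6 into an enol ether, which destroys the stereocentre.
- Fallback, from 6 and 11, returning at 13: cross-metathesis of 6 with the allylic alcohol 11, a more robust partner than the vinyl ketone, gives the allylic alcohol F5 as a mixture of carbinol epimers. MnO2 oxidises this doubly activated alcohol selectively, in the presence of the aryl aldehyde, to 13.

**Step 3.**
- What may go wrong: the benzylic, allylic alkoxide may transfer hydride to the aldehyde of 5 or isomerise to the propiophenone enolate before the rather electron-rich fluoroarene is substituted.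
- Fallback, from 4, returning at 6: the sodium alkoxide of 4 is combined with purchased 4-(benzyloxy)-2-fluorobenzonitrile, which has no hydride-accepting carbonyl and can be warmed, to give the nitrile F6. Reduction with (i-Bu)2AlH in toluene at −78 °C and hydrolysis of the aldimine with aqueous potassium sodium tartrate give 6.

## Further compounds

F1 | step 9 | 4-(benzyloxy)-2-{[(1S,2E)-1-[4-(benzyloxy)phenyl]-4-[2,4-bis(benzyloxy)-6-fluorophenyl]-4-oxobut-2-en-1-yl]oxy}benzoic acid | OC(=O)c1ccc(OCc2ccccc2)cc1O[C@H](c1ccc(OCc2ccccc2)cc1)/C=C/C(=O)c1c(F)cc(OCc2ccccc2)cc1OCc1ccccc1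
F2 | step 9 | (2S,3S)-7-(benzyloxy)-2-[4-(benzyloxy)phenyl]-3-{2-[2,4-bis(benzyloxy)-6-fluorophenyl]-2-oxoethyl}chroman-4-one (2,3-cis epimer of 14) | O=C1c2ccc(OCc3ccccc3)cc2O[C@H](c2ccc(OCc3ccccc3)cc2)[C@@H]1CC(=O)c1c(F)cc(OCc2ccccc2)cc1OCc1ccccc1
F3 | step 10 | lithium (Z)-enolate of 14 across C3''=C4'' | O=C1c2ccc(OCc3ccccc3)cc2O[C@H](c2ccc(OCc3ccccc3)cc2)[C@H]1/C=C(\O[Li])c1c(F)cc(OCc2ccccc2)cc1OCc1ccccc1
F4 | step 11 | triethylsilyl ether of 16 at the C2'' carbinol | O=C1c2ccc(OCc3ccccc3)cc2O[C@H](c2ccc(OCc3ccccc3)cc2)[C@H]1[C@H](C(=O)c1c(F)cc(OCc2ccccc2)cc1OCc1ccccc1)[C@H](O[Si](CC)(CC)CC)c1ccc(OCc2ccccc2)cc1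
F5 | step 8 | 4-(benzyloxy)-2-{[(1S,2E)-1-[4-(benzyloxy)phenyl]-4-[2,4-bis(benzyloxy)-6-fluorophenyl]-4-hydroxybut-2-en-1-yl]oxy}benzaldehyde (both carbinol epimers) | O=Cc1ccc(OCc2ccccc2)cc1O[C@H](c1ccc(OCc2ccccc2)cc1)/C=C/C(O)c1c(F)cc(OCc2ccccc2)cc1OCc1ccccc1
F6 | step 3 | 4-(benzyloxy)-2-{[(1S)-1-[4-(benzyloxy)phenyl]prop-2-en-1-yl]oxy}benzonitrile | N#Cc1ccc(OCc2ccccc2)cc1O[C@H](c1ccc(OCc2ccccc2)cc1)C=C
A1 | alternative 1 | 1-[4-(benzyloxy)-2-(tert-butyldimethylsilyloxy)phenyl]-4-[2,4-bis(benzyloxy)-6-(tert-butyldimethylsilyloxy)phenyl]butane-1,4-dione | O=C(CCC(=O)c1c(O[Si](C)(C)C(C)(C)C)cc(OCc2ccccc2)cc1OCc1ccccc1)c1ccc(OCc2ccccc2)cc1O[Si](C)(C)C(C)(C)C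
A2 | alternative 1 | bis-syn-aldol of A1 with two molecules of 1: the diketone A1 carrying a (4-benzyloxyphenyl)hydroxymethyl group on each of C3 and C3'', both carbinols set for ring closure with inversion | O=C(c1ccc(OCc2ccccc2)cc1O[Si](C)(C)C(C)(C)C)[C@@H]([C@@H](O)c1ccc(OCc2ccccc2)cc1)[C@H]([C@@H](O)c1ccc(OCc2ccccc2)cc1)C(=O)c1c(O[Si](C)(C)C(C)(C)C)cc(OCc2ccccc2)cc1OCc1ccccc1
A3 | alternative 2 | 3,3''-didehydro pentabenzyl biflavanone (C3=C3'' ene-dione), C2 and C2'' as in the target | O=C1c2ccc(OCc3ccccc3)cc2O[C@H](c2ccc(OCc3ccccc3)cc2)/C1=C1/C(=O)c2c(OCc3ccccc3)cc(OCc3ccccc3)cc2O[C@@H]1c1ccc(OCc2ccccc2)cc1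
A4 | alternative 3 | 7-(benzyloxy)-2-[4-(benzyloxy)phenyl]-3-[(E)-2-[4-(benzyloxy)phenyl]ethenyl]-4-methoxychromane, C2 and C3 as in the target, C4 either epimer | COC1c2ccc(OCc3ccccc3)cc2O[C@H](c2ccc(OCc3ccccc3)cc2)[C@H]1/C=C/c1ccc(OCc2ccccc2)cc1
A5 | alternative 3 | 2,4-bis(benzyloxy)-6-hydroxybenzaldehyde | O=Cc1c(O)cc(OCc2ccccc2)cc1OCc1ccccc1
A6 | alternative 3 | 3,3''-linked bis(4-methoxyflavan) pentabenzyl ether, C2, C3, C3'' and C2'' as in the target, C4 and C4'' either epimer | COC1c2ccc(OCc3ccccc3)cc2O[C@H](c2ccc(OCc3ccccc3)cc2)[C@H]1[C@H]1C(OC)c2c(OCc3ccccc3)cc(OCc3ccccc3)cc2O[C@@H]1c1ccc(OCc2ccccc2)cc1
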